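The benzene ring of the coumarin (C4a, C5, C6, C7, C8, C8a) is hexasubstituted, with the C7 oxygen between the methyl-bearing C6 and C8. It is disconnected at C5–C6 and C7–C8: four ring carbons come from a tetrasubstituted 2-pyrone-5-carboxylate that already holds the C8 methyl, the C8a oxygen (as a pivalate), the future C4 (as the ester) and the silyl-protected (S)-2-hydroxypropyl chain; C6 and C7 come from 1-(triisopropylsilyloxy)propyne. One thermal cycloaddition with loss of CO2 closes this ring with all six substituents placed and both oxygens differentiated. The ester then becomes the aldehyde for coumarin formation, and the dihydropyranone is closed last.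

Key step: step 7

Remark: the enol pivalate on the pyrone is assumed to be inert toward the siloxyalkyne at 110 °C, and both enantiomers of 3-hydroxybutanoic acid are taken as the commercial free acids.

Step 1
Reactants: 1 (S)-3-hydroxybutanoic acid
Product: 3 (S)-3-(tert-butyldiphenylsilyloxy)butanoic acid, via silyl ester 2 (not isolated)
Conditions: t-BuPh2SiCl (2.2 equiv), imidazole, DMF, rt; then K2CO3, MeOH/THF/H2O, rt; aq. HCl to pH 3
Reagents that add atoms: tert-butyl(chloro)diphenylsilane, CC(C)(C)[Si](Cl)(c1ccccc1)c1ccccc1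
Why: Hydroxyl and carboxyl are both silylated and the far more labile silyl ester is then cleaved selectively by carbonate, a standard protection that does not touch the stereocentre, which comes from the chiral pool.

Step 2
Reactants: 3 (S)-3-(tert-butyldiphenylsilyloxy)butanoic acid; 4 potassium methyl malonate
Product: 6 methyl (S)-5-(tert-butyldiphenylsilyloxy)-3-oxohexanoate, via acyl imidazolide 5 (not isolated)
Conditions: CDI, THF, rt; then 4, MgCl2, THF, rt → 45 °C; cold aq. HCl
Reagents that add atoms: none
Why: In the Masamune–Brooks homologation the acyl imidazolide C-acylates the magnesium enolate of the malonate half-ester under near-neutral conditions and decarboxylation gives the beta-keto ester, so the beta-silyloxy group is not eliminated.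

Step 3
Reactants: 7 methylmalonic acid
Product: 8 methylmalonyl dichloride
Conditions: SOCl2 (neat), DMF (cat.), 50 °C; distillation at reduced pressure
Reagents that add atoms: thionyl chloride, O=S(Cl)Cl
Why: Thionyl chloride converts the diacid into the diacid chloride in the standard way, and distillation gives acid-free material that is used at once.

Step 4
Reactants: 6 methyl (S)-5-(tert-butyldiphenylsilyloxy)-3-oxohexanoate; 8 methylmalonyl dichloride
Product: 9 methyl 6-[(S)-2-(tert-butyldiphenylsilyloxy)propyl]-4-hydroxy-3-methyl-2-oxo-2H-pyran-5-carboxylate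
Conditions: 8 (1.3 equiv, slow addition), PhMe, 80 °C, N2 purge
Reagents that add atoms: none
Why: The enol of the keto ester is acylated at its central carbon by one acid chloride group and the ketone enol oxygen then closes the lactone on the other, the classical condensation of malonyl dichlorides with 1,3-dicarbonyl compounds to 4-hydroxy-2-pyrones, here with C3 blocked by methyl against a second annulation and with a silyl ether chosen to withstand the hydrogen chloride that is swept out.

Step 5
Reactants: 9 methyl 6-[(S)-2-(tert-butyldiphenylsilyloxy)propyl]-4-hydroxy-3-methyl-2-oxo-2H-pyran-5-carboxylate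
Product: 10 methyl 6-[(S)-2-(tert-butyldiphenylsilyloxy)propyl]-3-methyl-2-oxo-4-(pivaloyloxy)-2H-pyran-5-carboxylate
Conditions: t-BuCOCl, Et3N, DMAP (cat.), CH2Cl2, 0 °C
Reagents that add atoms: pivaloyl chloride, CC(C)(C)C(=O)Cl
Why: The acidic 4-hydroxyl (a vinylogous carboxylic acid whose neighbours C3 and C5 are blocked) is O-acylated under nucleophilic catalysis to the enol pivalate, which keeps the diene electron-poor and needs no separate removal later.

Step 6
Reactants: 11 propyne
Product: 14 1-(triisopropylsilyloxy)prop-1-yne, via 1-propynyllithium 12 (not isolated), via lithium propynolate 13 (not isolated)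
Conditions: n-BuLi, THF, −78 °C; LiOOt-Bu (from t-BuOOH and LiN(SiMe3)2), −78 → 0 °C; i-Pr3SiOTf, −78 → 0 °C
Reagents that add atoms: tert-butyl hydroperoxide, CC(C)(C)OO; triisopropylsilyl trifluoromethanesulfonate, CC(C)[Si](OS(=O)(=O)C(F)(F)F)(C(C)C)C(C)C
Why: The lithium acetylide is oxidised by lithium tert-butyl peroxide to the lithium ynolate, which is silylated on oxygen by the hard, bulky silyl triflate, the known route from terminal alkynes to triisopropylsilyl ynol ethers.

Step 7
Reactants: 10 methyl 6-[(S)-2-(tert-butyldiphenylsilyloxy)propyl]-3-methyl-2-oxo-4-(pivaloyloxy)-2H-pyran-5-carboxylate; 14 1-(triisopropylsilyloxy)prop-1-yne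
Product: 16 methyl 6-[(S)-2-(tert-butyldiphenylsilyloxy)propyl]-3,5-dimethyl-2-(pivaloyloxy)-4-(triisopropylsilyloxy)benzoate, via bridged lactone 15 (not isolated)
Conditions: 14 (2.5 equiv), PhMe, 110 °C, sealed tube
Reagents that add atoms: none
Why: The methyl-bearing alkyne carbon, the nucleophilic end of the ynol ether, bonds to pyrone C6 (beta to the C5 ester, delta to the lactone carbonyl) and the siloxy carbon then bonds to C3 in an asynchronous inverse-electron-demand Diels–Alder reaction; the bridged lactone 15 expels CO2 by a retro-[4+2] step and the arene forms irreversibly. The closest known reaction type is the thermal cycloaddition of 2-pyrone carboxylates with ynamines, alkoxyalkynes and siloxyalkynes to benzoates. The benzene ring is closed by an intermolecular [4+2] cycloaddition of four pyrone carbons with two alkyne carbons and becomes aromatic through the cycloreversion. No stereocentre is created, since the bridgeheads of 15 are lost on aromatisation and the (S)-carbinol of the side chain is a spectator. The step needs regioselectivity (methyl carbon to C6, siloxy carbon to C3) and enough reactivity at two fully substituted diene termini: the first is secured by the matched polarisation of the ester-activated pyrone and the ynol ether, the second by the electron-poor enol pivalate, the excess of the slim linear alkyne and the irreversible loss of CO2. The bulky triisopropylsilyl group keeps the alkyne from isomerising to a silylketene at this temperature.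

Step 8
Reactants: 16 methyl 6-[(S)-2-(tert-butyldiphenylsilyloxy)propyl]-3,5-dimethyl-2-(pivaloyloxy)-4-(triisopropylsilyloxy)benzoate
Product: 17 3-[(S)-2-(tert-butyldiphenylsilyloxy)propyl]-2-(hydroxymethyl)-4,6-dimethyl-5-(triisopropylsilyloxy)phenol
Conditions: LiAlH4, THF, 0 °C; then H2O, aq. NaOH
Reagents that add atoms: none
Why: LiAlH4 cleaves the aryl pivalate and reduces the flanked methyl ester to the benzylic alcohol in one operation (the ortho aluminium phenoxide assists hydride delivery), while the silyl ethers are inert and 0 °C avoids over-reduction through an ortho-quinone methide.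

Step 9
Reactants: 17 3-[(S)-2-(tert-butyldiphenylsilyloxy)propyl]-2-(hydroxymethyl)-4,6-dimethyl-5-(triisopropylsilyloxy)phenol
Product: 18 6-[(S)-2-(tert-butyldiphenylsilyloxy)propyl]-2-hydroxy-3,5-dimethyl-4-(triisopropylsilyloxy)benzaldehyde
Conditions: MnO2 (activated, excess), CH2Cl2, rt
Reagents that add atoms: none
Why: Activated MnO2 oxidises benzylic alcohols chemoselectively and stops at the aldehyde, the usual way from ortho-hydroxybenzyl alcohols to salicylaldehydes, with the silyl ethers untouched.

Step 10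
Reactants: 18 6-[(S)-2-(tert-butyldiphenylsilyloxy)propyl]-2-hydroxy-3,5-dimethyl-4-(triisopropylsilyloxy)benzaldehyde; 19 ethyl acetoacetate
Product: 20 3-acetyl-5-[(S)-2-(tert-butyldiphenylsilyloxy)propyl]-6,8-dimethyl-7-(triisopropylsilyloxy)-2H-chromen-2-one
Conditions: piperidine (cat.), AcOH (cat.), EtOH, 50 °C
Reagents that add atoms: none
Why: Knoevenagel condensation of the salicylaldehyde with the beta-keto ester followed by lactonisation of the phenol onto the ethyl ester is the standard synthesis of 3-acetylcoumarins and is driven by formation of the conjugated lactone.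

Step 11
Reactants: 21 (R)-3-hydroxybutanoic acid
Product: 23 (R)-3-(tert-butyldimethylsilyloxy)butanoic acid, via silyl ester 22 (not isolated)
Conditions: t-BuMe2SiCl (2.2 equiv), imidazole, DMF, rt; then K2CO3, MeOH/THF/H2O, 0 °C → rt; aq. HCl to pH 4, 0 °C
Reagents that add atoms: tert-butyl(chloro)dimethylsilane, CC(C)(C)[Si](C)(C)Cl
Why: The same silylation and selective silyl ester cleavage as in step 1 is applied to the enantiomeric acid, which supplies the (R) stereocentre of the dihydropyranone from the chiral pool.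

Step 12
Reactants: 20 3-acetyl-5-[(S)-2-(tert-butyldiphenylsilyloxy)propyl]-6,8-dimethyl-7-(triisopropylsilyloxy)-2H-chromen-2-one; 23 (R)-3-(tert-butyldimethylsilyloxy)butanoic acid
Product: 25 (R)-5-(tert-butyldimethylsilyloxy)-1-{5-[(S)-2-(tert-butyldiphenylsilyloxy)propyl]-6,8-dimethyl-2-oxo-7-(triisopropylsilyloxy)-2H-chromen-3-yl}hexane-1,3-dione, via acyl imidazolide 24 (not isolated)
Conditions: 23, CDI, THF, rt (gives 24); separately 20, LiN(SiMe3)2 (2.2 equiv), THF, −78 °C; solution of 24 added, −78 → −20 °C; aq. NH4Cl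
Reagents that add atoms: none
Why: In this crossed Claisen condensation the kinetic lithium enolate of the methyl ketone is C-acylated by the acyl imidazolide and the second equivalent of base takes up the more acidic 1,3-diketone; the stereocentre of the donor is beta to the carbonyl and cannot epimerise, and C4 of the coumarin is shielded by the C5 side chain.

Step 13
Reactants: 25 (R)-5-(tert-butyldimethylsilyloxy)-1-{5-[(S)-2-(tert-butyldiphenylsilyloxy)propyl]-6,8-dimethyl-2-oxo-7-(triisopropylsilyloxy)-2H-chromen-3-yl}hexane-1,3-dione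
Product: 26 (R)-5-hydroxy-1-{7-hydroxy-5-[(S)-2-hydroxypropyl]-6,8-dimethyl-2-oxo-2H-chromen-3-yl}hexane-1,3-dione
Conditions: Bu4NF (6 equiv), AcOH (6 equiv), THF, rt → 40 °C
Reagents that add atoms: none
Why: Buffered fluoride cleaves the aryl and both alkyl silyl ethers at silicon without touching any C–O bond, so both carbinol configurations are kept, and the 1,3-diketone is protected as its enol or enolate against retro-aldol cleavage and elimination.

Step 14
Reactants: 26 (R)-5-hydroxy-1-{7-hydroxy-5-[(S)-2-hydroxypropyl]-6,8-dimethyl-2-oxo-2H-chromen-3-yl}hexane-1,3-dione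
Product: 28 7-hydroxy-5-[(S)-2-hydroxypropyl]-6,8-dimethyl-3-[(R)-2-methyl-4-oxo-3,4-dihydro-2H-pyran-6-yl]-2H-chromen-2-one (CNP0308039.1), via cyclic hemiketal 27 (not isolated)
Conditions: p-TsOH·H2O (cat.), CH2Cl2/THF, rt
Reagents that add atoms: none
Why: Acid-catalysed addition of the delta-hydroxyl to the coumarin-bound carbonyl gives the six-membered hemiketal 27, whose dehydration to the vinylogous ester is the standard cyclodehydration of delta-hydroxy-1,3-diketones to 2,3-dihydro-4H-pyran-4-ones; the C–O bond at the stereocentre stays intact, so the (R) configuration is retained.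

Compound list

1 | (S)-3-hydroxybutanoic acid | OC(=O)C[C@H](C)O | starting material
2 | tert-butyldiphenylsilyl (S)-3-(tert-butyldiphenylsilyloxy)butanoate | O=C(C[C@H](C)O[Si](c1ccccc1)(c2ccccc2)C(C)(C)C)O[Si](c3ccccc3)(c4ccccc4)C(C)(C)C | intermediate
3 | (S)-3-(tert-butyldiphenylsilyloxy)butanoic acid | OC(=O)C[C@H](C)O[Si](c1ccccc1)(c2ccccc2)C(C)(C)C | intermediate
4 | potassium methyl malonate (potassium 3-methoxy-3-oxopropanoate) | COC(=O)CC(=O)[O-].[K+] | starting material
5 | (S)-3-(tert-butyldiphenylsilyloxy)-1-(1H-imidazol-1-yl)butan-1-one | O=C(C[C@H](C)O[Si](c1ccccc1)(c2ccccc2)C(C)(C)C)n3ccnc3 | intermediate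
6 | methyl (S)-5-(tert-butyldiphenylsilyloxy)-3-oxohexanoate | COC(=O)CC(=O)C[C@H](C)O[Si](c1ccccc1)(c2ccccc2)C(C)(C)C | intermediate
7 | methylmalonic acid | CC(C(=O)O)C(=O)O | starting material
8 | methylmalonyl dichloride (2-methylpropanedioyl dichloride) | CC(C(=O)Cl)C(=O)Cl | intermediate
9 | methyl 6-[(S)-2-(tert-butyldiphenylsilyloxy)propyl]-4-hydroxy-3-methyl-2-oxo-2H-pyran-5-carboxylate | COC(=O)C1=C(C[C@H](C)O[Si](c2ccccc2)(c3ccccc3)C(C)(C)C)OC(=O)C(C)=C1O | intermediate
10 | methyl 6-[(S)-2-(tert-butyldiphenylsilyloxy)propyl]-3-methyl-2-oxo-4-(pivaloyloxy)-2H-pyran-5-carboxylate | COC(=O)C1=C(C[C@H](C)O[Si](c2ccccc2)(c3ccccc3)C(C)(C)C)OC(=O)C(C)=C1OC(=O)C(C)(C)C | intermediate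
11 | propyne | CC#C | starting material
12 | 1-propynyllithium | [Li]C#CC | intermediate
13 | lithium prop-1-yn-1-olate | CC#C[O-].[Li+] | intermediate
14 | 1-(triisopropylsilyloxy)prop-1-yne | CC#CO[Si](C(C)C)(C(C)C)C(C)C | intermediate
15 | methyl 1-[(S)-2-(tert-butyldiphenylsilyloxy)propyl]-4,7-dimethyl-3-oxo-5-(pivaloyloxy)-8-(triisopropylsilyloxy)-2-oxabicyclo[2.2.2]octa-5,7-diene-6-carboxylate (bridgehead configuration not defined) | COC(=O)C1=C(OC(=O)C(C)(C)C)C2(C)C(=O)OC1(C[C@H](C)O[Si](c3ccccc3)(c4ccccc4)C(C)(C)C)C(C)=C2O[Si](C(C)C)(C(C)C)C(C)C | intermediate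
16 | methyl 6-[(S)-2-(tert-butyldiphenylsilyloxy)propyl]-3,5-dimethyl-2-(pivaloyloxy)-4-(triisopropylsilyloxy)benzoate | COC(=O)c1c(OC(=O)C(C)(C)C)c(C)c(O[Si](C(C)C)(C(C)C)C(C)C)c(C)c1C[C@H](C)O[Si](c2ccccc2)(c3ccccc3)C(C)(C)C | intermediate
17 | 3-[(S)-2-(tert-butyldiphenylsilyloxy)propyl]-2-(hydroxymethyl)-4,6-dimethyl-5-(triisopropylsilyloxy)phenol | OCc1c(O)c(C)c(O[Si](C(C)C)(C(C)C)C(C)C)c(C)c1C[C@H](C)O[Si](c2ccccc2)(c3ccccc3)C(C)(C)C | intermediate
18 | 6-[(S)-2-(tert-butyldiphenylsilyloxy)propyl]-2-hydroxy-3,5-dimethyl-4-(triisopropylsilyloxy)benzaldehyde | O=Cc1c(O)c(C)c(O[Si](C(C)C)(C(C)C)C(C)C)c(C)c1C[C@H](C)O[Si](c2ccccc2)(c3ccccc3)C(C)(C)C | intermediate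
19 | ethyl acetoacetate | CCOC(=O)CC(C)=O | starting material
20 | 3-acetyl-5-[(S)-2-(tert-butyldiphenylsilyloxy)propyl]-6,8-dimethyl-7-(triisopropylsilyloxy)-2H-chromen-2-one | CC(=O)c1cc2c(C[C@H](C)O[Si](c3ccccc3)(c4ccccc4)C(C)(C)C)c(C)c(O[Si](C(C)C)(C(C)C)C(C)C)c(C)c2oc1=O | intermediate
21 | (R)-3-hydroxybutanoic acid | OC(=O)C[C@@H](C)O | starting material
22 | tert-butyldimethylsilyl (R)-3-(tert-butyldimethylsilyloxy)butanoate | O=C(C[C@@H](C)O[Si](C)(C)C(C)(C)C)O[Si](C)(C)C(C)(C)C | intermediate
23 | (R)-3-(tert-butyldimethylsilyloxy)butanoic acid | OC(=O)C[C@@H](C)O[Si](C)(C)C(C)(C)C | intermediate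
24 | (R)-3-(tert-butyldimethylsilyloxy)-1-(1H-imidazol-1-yl)butan-1-one | O=C(C[C@@H](C)O[Si](C)(C)C(C)(C)C)n1ccnc1 | intermediate
25 | (R)-5-(tert-butyldimethylsilyloxy)-1-{5-[(S)-2-(tert-butyldiphenylsilyloxy)propyl]-6,8-dimethyl-2-oxo-7-(triisopropylsilyloxy)-2H-chromen-3-yl}hexane-1,3-dione | O=C(CC(=O)C[C@@H](C)O[Si](C)(C)C(C)(C)C)c1cc2c(C[C@H](C)O[Si](c3ccccc3)(c4ccccc4)C(C)(C)C)c(C)c(O[Si](C(C)C)(C(C)C)C(C)C)c(C)c2oc1=O | intermediate
26 | (R)-5-hydroxy-1-{7-hydroxy-5-[(S)-2-hydroxypropyl]-6,8-dimethyl-2-oxo-2H-chromen-3-yl}hexane-1,3-dione | O=C(CC(=O)C[C@@H](C)O)c1cc2c(C[C@H](C)O)c(C)c(O)c(C)c2oc1=O | intermediate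
27 | 7-hydroxy-3-[(6R)-2-hydroxy-6-methyl-4-oxotetrahydro-2H-pyran-2-yl]-5-[(S)-2-hydroxypropyl]-6,8-dimethyl-2H-chromen-2-one (hemiketal carbon not defined) | OC3(CC(=O)C[C@@H](C)O3)c1cc2c(C[C@H](C)O)c(C)c(O)c(C)c2oc1=O | intermediate
28 | 7-hydroxy-5-[(S)-2-hydroxypropyl]-6,8-dimethyl-3-[(R)-2-methyl-4-oxo-3,4-dihydro-2H-pyran-6-yl]-2H-chromen-2-one (CNP0308039.1) | Cc1c(O)c(C)c2oc(=O)c(C3=CC(=O)C[C@@H](C)O3)cc2c1C[C@H](C)O | target

Total step count: 14.
Longest linear sequence: 11 steps (1, 2, 4, 5, 7, 8, 9, 10, 12, 13, 14).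

Steps most likely to fail

Step 7. The cycloaddition may be too slow at the two fully substituted diene termini, so that thermal isomerisation of the siloxyalkyne to a silylketene or loss of the pivaloyl group overtakes ring formation. The fallback sets out from 10 and comes back at 16. The two-carbon partner is changed from an alkyne to a ketene acetal, 1,1-bis(trimethylsilyloxy)prop-1-ene F1, made from propanoic acid with LiN(i-Pr)2 (2 equiv) and Me3SiCl. Heated with 10 in toluene at 110 °C, it should add with the same orientation (its CH(CH3) carbon to pyrone C6, its acetal carbon to C3). Loss of CO2 and then of trimethylsilanol should give the aryl trimethylsilyl ether F2. Dilute aqueous HCl in THF on work-up frees the phenol F3, and i-Pr3SiOTf with 2,6-lutidine in CH2Cl2 converts F3 into 16. This is the known benzannulation of pyrone carboxylates with ketene acetals, in which aromatisation comes from elimination instead of from the alkyne oxidation level.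

Step 4. The hydrogen chloride released may cleave or eliminate the silyl ether, and the diacid chloride may self-condense through its ketene faster than it acylates the keto ester. The fallback sets out from 6 and comes back at 9. The one-pot double acylation is replaced by a base-mediated two-stage sequence. Magnesium-chelate C-acylation of 6 (MgCl2, pyridine, CH2Cl2, 0 °C) with methyl 3-chloro-2-methyl-3-oxopropanoate F4 (from commercial 3-methoxy-2-methyl-3-oxopropanoic acid and oxalyl chloride) gives dimethyl 2-[(S)-3-(tert-butyldiphenylsilyloxy)butanoyl]-4-methyl-3-oxopentanedioate F5. DBU in toluene then closes the lactone through the ketone enol oxygen with loss of methanol to give 9. No free acid meets the silyl ether on this path.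

Step 12. The enolate or the amide base may add to C4 of the acetylcoumarin (self-condensation), the enolate may be acylated on oxygen, or the acyl donor may be deprotonated and lose silanolate by beta-elimination. The fallback sets out from 20 and 23 and comes back at 25. Acylation is replaced by aldol addition and oxidation. Acid 23 is reduced with BH3·THF to (R)-3-(tert-butyldimethylsilyloxy)butan-1-ol F6, which is oxidised with Dess–Martin periodinane to (R)-3-(tert-butyldimethylsilyloxy)butanal F7. The lithium enolate of 20 (LiN(SiMe3)2, 1.1 equiv, THF, −78 °C) adds to F7 to give the beta-hydroxy ketone F8, whose new carbinol configuration is irrelevant. Dess–Martin oxidation of F8 gives the 1,3-diketone 25.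

Further compounds

F1 | step 7 | 1,1-bis(trimethylsilyloxy)prop-1-ene | CC=C(O[Si](C)(C)C)O[Si](C)(C)C
F2 | step 7 | methyl 6-[(S)-2-(tert-butyldiphenylsilyloxy)propyl]-3,5-dimethyl-2-(pivaloyloxy)-4-(trimethylsilyloxy)benzoate | COC(=O)c1c(OC(=O)C(C)(C)C)c(C)c(O[Si](C)(C)C)c(C)c1C[C@H](C)O[Si](c2ccccc2)(c3ccccc3)C(C)(C)C
F3 | step 7 | methyl 6-[(S)-2-(tert-butyldiphenylsilyloxy)propyl]-4-hydroxy-3,5-dimethyl-2-(pivaloyloxy)benzoate | COC(=O)c1c(OC(=O)C(C)(C)C)c(C)c(O)c(C)c1C[C@H](C)O[Si](c2ccccc2)(c3ccccc3)C(C)(C)C
F4 | step 4 | methyl 3-chloro-2-methyl-3-oxopropanoate | COC(=O)C(C)C(=O)Cl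
F5 | step 4 | dimethyl 2-[(S)-3-(tert-butyldiphenylsilyloxy)butanoyl]-4-methyl-3-oxopentanedioate | COC(=O)C(C(=O)C[C@H](C)O[Si](c1ccccc1)(c2ccccc2)C(C)(C)C)C(=O)C(C)C(=O)OC
F6 | step 12 | (R)-3-(tert-butyldimethylsilyloxy)butan-1-ol | OCC[C@@H](C)O[Si](C)(C)C(C)(C)C
F7 | step 12 | (R)-3-(tert-butyldimethylsilyloxy)butanal | O=CC[C@@H](C)O[Si](C)(C)C(C)(C)C
F8 | step 12 | (5R)-5-(tert-butyldimethylsilyloxy)-1-{5-[(S)-2-(tert-butyldiphenylsilyloxy)propyl]-6,8-dimethyl-2-oxo-7-(triisopropylsilyloxy)-2H-chromen-3-yl}-3-hydroxyhexan-1-one | O=C(CC(O)C[C@@H](C)O[Si](C)(C)C(C)(C)C)c1cc2c(C[C@H](C)O[Si](c3ccccc3)(c4ccccc4)C(C)(C)C)c(C)c(O[Si](C(C)C)(C(C)C)C(C)C)c(C)c2oc1=O
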